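## Analysis of the target

- The target is a heliangolide-type germacranolide. Germacrane numbering is used throughout: ring atoms C1–C10, lactone carbons C11–C13, C14 the methyl on C10, C15 the methyl on C4. The ten-membered carbocycle is trans-fused at C6/C7 to an α-methylene-γ-butyrolactone whose ring oxygen sits on C6.
- The ring carries a Z trisubstituted olefin C4=C5 flanked by two oxygenated carbons, C3 (isobutyrate, S) and C6 (lactone oxygen, R), and a trans C1–C10 epoxide (1R,10R). C8 (R) bears an ester of (2R,3S)-2,3-dimethyloxirane-2-carboxylic acid; the SMILES shows the two methyl groups cis, so this is the epoxide of tiglic acid.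
- Six of the eight stereocentres lie on the medium ring. C6/C7/C8 form a contiguous triad: O6 and C11 trans, C11 and O8 cis, O6 and O8 1,3-anti. C3 is separated from the triad by the Z olefin. C1/C10 follow from the face of an E olefin.
- Sensitive groups are the exo-methylene lactone (Michael acceptor), three acyl–oxygen bonds that must stay differentiated (a free 8-hydroxyl can relactonise to the 8,12-olide under base), two epoxides, and, before the last step, a 1(10),4-diene prone to acid-induced transannular cyclisation.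
- The hard part is the ring itself: a ten-membered closure with a Z olefin between two carbinol carbons, and stereocontrol on a flexible ring.
- The feature that invites the key step: ring atoms C1–C2–C3–C4(=C5)–C6, with the cis olefin and oxygen on C3 and C6, are a 4-oxygenated cyclohex-2-en-1-one once a C1–C6 bond is added. The remaining atoms C6(O)–C7–C8(O)–C9–C10(=C1) then complete the retron of an oxy-Cope rearrangement: carbonyl at C6, E olefin C1=C10, new σ bond C8–C9. That cyclohexenone, with C9/C10/C14 as an isopropenyl group on C1, has the carbon skeleton of carvone.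

## Retrosynthetic reasoning

**27 ⇒ 26 (C1–O and C10–O).** The ring epoxide is cut first because it is the most acid-labile group and because its precursor, the E olefin C1=C10, is what the key step produces. In the forward direction a peracid has to select C1=C10 among three olefins and attack its outer face.

**26 ⇒ 25 ⇒ 24 (acyl–O bond at C3).** The isobutyrate has an acidic α-hydrogen and cannot be present when the lactone enolate is made, so O3 travels as a silyl ether and is acylated late.

**24 ⇒ 20 (C11=C13).** The exo-methylene carbon is added to the finished lactone; the C8 ester in 20 has no α-hydrogen, so only C11 can be enolised.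

**20 ⇒ 15 + 18 (C6–H, O8–acyl and O6–C12).** The 1,3-anti relation of O6 and O8 is the signature of an intramolecular hydride transfer of the Tishchenko type from a hemiacetal on O8 to a C6 ketone. If the hydride donor is the aldehyde 18 of the side chain itself, one operation sets C6, installs the complete C8 ester and, by blocking O8, leaves O6 as the only hydroxyl that can close the lactone. This removes the 6,12- versus 8,12-olide ambiguity.

**15 ⇒ 14 (O8–benzyl bond).** Only a protecting group is removed; the tert-butyl ester at C12 is chosen so that the freed 8-hydroxyl cannot lactonise prematurely.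

**14 ⇒ 11 (key: form C8–C9 and C7–C11, cut C1–C6).** A [3,3] shift of the alkoxide of 11 expands the cyclohexene by four atoms to the ten-membered ring. The Z olefin C4=C5 is already locked in the six-membered ring, C1=C10 is formed E, C8 is set by chirality transfer from C1, and the enolate released at C6/C7 is alkylated in the same flask to bring in C11/C12. The precursor 11 is a cyclohexenol with three stereocentres; the product 14 holds the complete ring, both ring olefins, C7, C8 and fourteen of the fifteen skeletal carbons.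

**11 ⇒ 4 + 8 (C6–C7).** A 1,2-addition of the cis-alkoxyvinyl metal derived from 8 to enone 4 joins the two fragments. The addition has to occur trans to the isopropenyl group.

**4 ⇒ 3 ⇒ 2 ⇒ 1 (C6=O, O3–Si, C3–H).** The carbonyl of (S)-carvone (1) becomes the C3 oxygen of the target, the ring olefin of 1 becomes C4=C5, and the isopropenyl carbon becomes C1. An allylic oxidation places the future C6 carbonyl next to it.

**8 ⇒ 6 ⇒ 5 and 18 ⇒ 17 ⇒ 16.** The two small partners come from the alcohol 5 (vinylation, then bromination and elimination) and from the allylic alcohol 16 (asymmetric epoxidation, then oxidation).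

## Alternatives that were turned down

**Alternative 1:** the textbook disconnection. Cut C6–C7 and the lactone C12–O bond; the forward key step is an intramolecular CrCl2-mediated (Nozaki–Hiyama–Kishi type) allylation of the Z enal in the open-chain bromide A1, followed by lactonisation.
- A1 already contains all fifteen carbons, both trisubstituted olefins and the C3 and C8 stereocentres, so it needs a long linear sequence and the cyclisation removes little complexity.
- The Z enal is configurationally labile towards the Lewis-acidic chromium salts; isomerisation leads into the 4E series.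
- The C6/C7 configuration would depend on remote induction from C8 through a strained ten-membered transition state under high dilution.

**Alternative 2:** cut C4=C5. The forward key step is ring-closing metathesis of the triene A2 (isopropenyl terminus at C4, vinyl group on C6) with a second-generation Grubbs catalyst, which would give 26 directly.
- The new olefin is trisubstituted, lies between two oxygen-bearing allylic carbons, and must be Z in a ten-membered ring; initiation at both termini is slow and dimerisation is favoured.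
- Nothing in A2 controls the geometry.
- A2 contains three further olefins that can engage the carbene, and the C6/C7/C8 triad would have to be built acyclically first.

**Alternative 3:** cut C6–C7 by ring contraction. The forward key step is a [2,3]-Wittig rearrangement of the thirteen-membered diallyl ether A3 (oxygen bridging C6 and C12).
- The base must choose between two allylic α-oxy methylene groups (C6 and C12), and the Z allyl anion can lose its geometry.
- The syn/anti outcome at C6/C7 rests on transannular induction from C8.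
- After the contraction C12 is only a methyl group of an isopropenyl unit, so an allylic oxidation, a second oxidation and a lactonisation must follow in the presence of three other allylic systems. The precursor again holds the whole carbon chain.

Key step: step 7

## Route

Remark: in the steps, atoms of the cyclohexene intermediates are related to the target as follows. In enone 4, C1 (C=O) = target C6, C2 = C5, C3 = C4, C4 = C3, C5 = C2, C6 = C1; the isopropenyl group supplies C10, C14 and C9.

Step 1
Reactants: 1 (S)-(+)-carvone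
Product: 2 (1S,5S)-2-methyl-5-(prop-1-en-2-yl)cyclohex-2-en-1-ol (cis-carveol)
Conditions: NaBH4, CeCl3·7H2O, MeOH, −20 °C
Reagents that add atoms: none
Why: Luche 1,2-reduction; axial hydride delivery to the enone should give the equatorial alcohol cis to the isopropenyl group, which sets the carbinol centre (1S), the future C3 of the target.

Step 2
Reactants: 2 (1S,5S)-2-methyl-5-(prop-1-en-2-yl)cyclohex-2-en-1-ol
Product: 3 tert-butyldimethyl{[(1S,5S)-2-methyl-5-(prop-1-en-2-yl)cyclohex-2-en-1-yl]oxy}silane
Conditions: TBSCl, imidazole, DMF, 23 °C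
Reagents that add atoms: tert-butyldimethylsilyl chloride, CC(C)(C)[Si](C)(C)Cl
Why: Standard silylation of a secondary allylic alcohol; the silyl ether should survive the organometallic, strongly basic, oxidative and mildly acidic steps up to step 13.

Step 3
Reactants: 3 tert-butyldimethyl{[(1S,5S)-2-methyl-5-(prop-1-en-2-yl)cyclohex-2-en-1-yl]oxy}silane
Product: 4 (4S,6S)-4-[(tert-butyldimethylsilyl)oxy]-3-methyl-6-(prop-1-en-2-yl)cyclohex-2-en-1-one
Conditions: CrO3, 3,5-dimethylpyrazole, CH2Cl2, −20 °C
Reagents that add atoms: chromium trioxide, O=[Cr](=O)=O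
Why: Allylic C–H oxidation of a cyclohexene to the enone with the CrO3–pyrazole complex; the ring CH2 next to the unsubstituted olefin carbon is the site that leads to a conjugated enone, while the C–H on the silyloxy carbon is shielded by the silyl group and the methyl. The base-free conditions should leave the new α-stereocentre (6S) untouched.

Step 4
Reactants: 5 (4-methoxyphenyl)methanol
Product: 6 1-[(ethenyloxy)methyl]-4-methoxybenzene
Conditions: Pd(OAc)2 (cat.), 1,10-phenanthroline (cat.), ethyl vinyl ether (excess), CH2Cl2, 23 °C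
Reagents that add atoms: ethyl vinyl ether, C=COCC
Why: Palladium-catalysed transfer vinylation (vinyl ether exchange), driven by the excess of ethyl vinyl ether.

Step 5
Reactants: 6 1-[(ethenyloxy)methyl]-4-methoxybenzene
Product: 8 1-{[(Z)-2-bromoethenyl]oxymethyl}-4-methoxybenzene, via dibromide 7 (not isolated)
Conditions: Br2, CH2Cl2, −78 °C; then DBU, −78 → 23 °C
Reagents that add atoms: bromine, BrBr
Why: Bromine addition to the enol ether and dehydrobromination of the α-bromo ether; as with simple alkyl vinyl ethers the elimination should give mainly the cis (Z) 2-bromovinyl ether, and the low temperature keeps bromine away from the anisyl ring.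

Step 6
Reactants: 8 1-{[(Z)-2-bromoethenyl]oxymethyl}-4-methoxybenzene; 4 (4S,6S)-4-[(tert-butyldimethylsilyl)oxy]-3-methyl-6-(prop-1-en-2-yl)cyclohex-2-en-1-one
Product: 11 (1S,4S,6S)-4-[(tert-butyldimethylsilyl)oxy]-1-{(Z)-2-[(4-methoxyphenyl)methoxy]ethenyl}-3-methyl-6-(prop-1-en-2-yl)cyclohex-2-en-1-ol, via vinyllithium 9 (not isolated), via vinylcerium dichloride 10 (not isolated)
Conditions: 8, t-BuLi (2 equiv), Et2O, −78 °C; CeCl3, THF, −78 °C; then 4, −78 °C; aq. NaHCO3 work-up
Reagents that add atoms: none
Why: Bromine–lithium exchange with retention gives the configurationally stable cis-2-alkoxyvinyllithium; the organocerium reagent adds 1,2 to the enolisable enone without deprotonating it. Attack on the carbonyl face opposite to the α-isopropenyl group (the cis silyloxy group lies on the same side) should give the 1S carbinol with the alkenyl group trans to the isopropenyl group; the acid-labile product is purified on base-washed silica.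

Step 7
Reactants: 11 (1S,4S,6S)-4-[(tert-butyldimethylsilyl)oxy]-1-{(Z)-2-[(4-methoxyphenyl)methoxy]ethenyl}-3-methyl-6-(prop-1-en-2-yl)cyclohex-2-en-1-ol
Product: 14 tert-butyl 2-[(1R,3Z,5S,7E,10R)-5-[(tert-butyldimethylsilyl)oxy]-10-[(4-methoxyphenyl)methoxy]-4,8-dimethyl-2-oxocyclodeca-3,7-dien-1-yl]acetate, via potassium alkoxide 12 (not isolated), via potassium enolate 13 (not isolated)
Conditions: KN(SiMe3)2, THF (no crown ether), 0 → 40 °C; then BrCH2CO2t-Bu, −78 → −40 °C
Reagents that add atoms: tert-butyl bromoacetate, BrCC(=O)OC(C)(C)C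
Why: Deprotonation gives alkoxide 12, whose anionic oxy-Cope [3,3] shift through a chair transition state breaks the C1–C6 bond of the cyclohexene and forms C8–C9, and the enolate 13 so released is alkylated on C7 by the bromoacetate; the closest known reaction type is the anionic oxy-Cope ring expansion of 1,2-dialkenylcyclohexenols to cyclodecadienones with in situ enolate alkylation, including dienes with an enol ether terminus. The ten-membered ring is not closed by a cyclisation but arises by four-atom ring expansion of the six-membered ring, so the Z olefin C4=C5 is inherited from the cyclohexene. The trans, diequatorial alkenyl groups of 11 allow only the chair with both ring bonds equatorial, which makes C1=C10 E. C8 is set by chirality transfer from C1 (the isopropenyl-bearing carbon, 6S in 11, which becomes sp2): this carbon fixes the sense of the chair, and the Z enol ether places the benzyloxy oxygen axial, syn to the axial oxide and bridged to it by K+, which should give 8R. The same bridge persists in 13 as a six-membered potassium chelate that holds the C8–O bond in the enolate plane with C9 on one face and only H8 on the other, so the electrophile should enter anti to C9 (the sense known for alkylation of chelated β-alkoxy enolates) and give 7R. The step needs chair over boat (secured by the trans arrangement of the two alkenyl groups), C- over O-alkylation (soft haloacetate, potassium enolate in THF) and survival of the β-alkoxy enolate (the chelate keeps the C8–O bond orthogonal to the enolate π system, and trapping is done cold). C3 is a spectator throughout.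

Step 8
Reactants: 14 tert-butyl 2-[(1R,3Z,5S,7E,10R)-5-[(tert-butyldimethylsilyl)oxy]-10-[(4-methoxyphenyl)methoxy]-4,8-dimethyl-2-oxocyclodeca-3,7-dien-1-yl]acetate
Product: 15 tert-butyl 2-[(1R,3Z,5S,7E,10R)-5-[(tert-butyldimethylsilyl)oxy]-10-hydroxy-4,8-dimethyl-2-oxocyclodeca-3,7-dien-1-yl]acetate
Conditions: DDQ, CH2Cl2/pH 7 buffer, 0 °C
Reagents that add atoms: none
Why: Oxidative cleavage of the 4-methoxybenzyl ether; the silyl ether, the olefins and the enone are inert to DDQ, and the tert-butyl ester should keep the freed 8-hydroxyl from lactonising onto C12.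

Step 9
Reactants: 16 (2E)-2-methylbut-2-en-1-ol
Product: 17 [(2S,3S)-2,3-dimethyloxiran-2-yl]methanol
Conditions: Ti(O-i-Pr)4 (cat.), L-(+)-diethyl tartrate (cat.), t-BuOOH, 4 Å molecular sieves, CH2Cl2, −20 °C
Reagents that add atoms: tert-butyl hydroperoxide, CC(C)(C)OO
Why: Sharpless asymmetric epoxidation; with the L-(+)-tartrate the oxygen is delivered to the face of the E allylic alcohol that gives the (2S,3S) epoxy alcohol, which sets both stereocentres of the side chain.

Step 10
Reactants: 17 [(2S,3S)-2,3-dimethyloxiran-2-yl]methanol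
Product: 18 (2R,3S)-2,3-dimethyloxirane-2-carbaldehyde
Conditions: Dess–Martin periodinane, pyridine, CH2Cl2, 0 → 23 °C; used as a dried solution
Reagents that add atoms: none
Why: Mild oxidation of the primary alcohol to a non-enolisable epoxy aldehyde; the descriptor at C2 changes from S to R only through the priority rules.

Step 11
Reactants: 15 tert-butyl 2-[(1R,3Z,5S,7E,10R)-5-[(tert-butyldimethylsilyl)oxy]-10-hydroxy-4,8-dimethyl-2-oxocyclodeca-3,7-dien-1-yl]acetate; 18 (2R,3S)-2,3-dimethyloxirane-2-carbaldehyde
Product: 20 (3aR,4R,6E,9S,10Z,11aR)-9-[(tert-butyldimethylsilyl)oxy]-6,10-dimethyl-2-oxo-2,3,3a,4,5,8,9,11a-octahydrocyclodeca[b]furan-4-yl (2R,3S)-2,3-dimethyloxirane-2-carboxylate, via hydroxy ester 19 (not isolated)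
Conditions: 18 (excess), SmI2 (0.3 equiv), THF, −10 °C; then CSA (cat.), CH2Cl2, 23 °C
Reagents that add atoms: none
Why: Evans–Tishchenko reduction: the samarium-bound hemiacetal formed from the 8-hydroxyl and 18 transfers its hydride intramolecularly to the C6 ketone through a chair-like transition state with C5, C9 and C11 equatorial, which should give the 1,3-anti alcohol (6R) and at the same time turn the aldehyde into the C8 ester. The 6-hydroxyl is then the only free hydroxyl, so acid-catalysed lactonisation onto the tert-butyl ester can only give the trans 6,12-olide.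

Step 12
Reactants: 20 (3aR,4R,6E,9S,10Z,11aR)-9-[(tert-butyldimethylsilyl)oxy]-6,10-dimethyl-2-oxo-2,3,3a,4,5,8,9,11a-octahydrocyclodeca[b]furan-4-yl (2R,3S)-2,3-dimethyloxirane-2-carboxylate
Product: 24 (3aR,4R,6E,9S,10Z,11aR)-9-[(tert-butyldimethylsilyl)oxy]-6,10-dimethyl-3-methylidene-2-oxo-2,3,3a,4,5,8,9,11a-octahydrocyclodeca[b]furan-4-yl (2R,3S)-2,3-dimethyloxirane-2-carboxylate, via lithium enolate 21 (not isolated), via Mannich base 22 (not isolated), via methiodide 23 (not isolated)
Conditions: LiN(SiMe3)2, THF, −78 °C; CH2=NMe2+ I−, −78 → 0 °C; MeI, MeOH, 23 °C; aq. NaHCO3, CH2Cl2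
Reagents that add atoms: N,N-dimethylmethyleneiminium iodide, C=[N+](C)C.[I-]
Why: Lactone enolate Mannich reaction with the iminium salt, quaternisation and elimination is the standard α-methylenation of γ-lactones; the C8 ester has no α-hydrogen, so only C11 is deprotonated, and the new centre at C11 disappears in the elimination.

Step 13
Reactants: 24 (3aR,4R,6E,9S,10Z,11aR)-9-[(tert-butyldimethylsilyl)oxy]-6,10-dimethyl-3-methylidene-2-oxo-2,3,3a,4,5,8,9,11a-octahydrocyclodeca[b]furan-4-yl (2R,3S)-2,3-dimethyloxirane-2-carboxylate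
Product: 25 (3aR,4R,6E,9S,10Z,11aR)-9-hydroxy-6,10-dimethyl-3-methylidene-2-oxo-2,3,3a,4,5,8,9,11a-octahydrocyclodeca[b]furan-4-yl (2R,3S)-2,3-dimethyloxirane-2-carboxylate
Conditions: Et3N·3HF, THF, 23 °C
Reagents that add atoms: none
Why: Fluoride cleavage of the allylic silyl ether under nearly neutral conditions, which should spare the exo-methylene lactone, the glycidic ester and the diene.

Step 14
Reactants: 25 (3aR,4R,6E,9S,10Z,11aR)-9-hydroxy-6,10-dimethyl-3-methylidene-2-oxo-2,3,3a,4,5,8,9,11a-octahydrocyclodeca[b]furan-4-yl (2R,3S)-2,3-dimethyloxirane-2-carboxylate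
Product: 26 (3aR,4R,6E,9S,10Z,11aR)-6,10-dimethyl-3-methylidene-9-[(2-methylpropanoyl)oxy]-2-oxo-2,3,3a,4,5,8,9,11a-octahydrocyclodeca[b]furan-4-yl (2R,3S)-2,3-dimethyloxirane-2-carboxylate
Conditions: (i-PrCO)2O, DMAP (cat.), Et3N, CH2Cl2, 0 °C
Reagents that add atoms: isobutyric anhydride, CC(C)C(=O)OC(=O)C(C)C
Why: DMAP-catalysed acylation of the secondary allylic 3-hydroxyl with retention at C3; no other hydroxyl is free.

Step 15
Reactants: 26 (3aR,4R,6E,9S,10Z,11aR)-6,10-dimethyl-3-methylidene-9-[(2-methylpropanoyl)oxy]-2-oxo-2,3,3a,4,5,8,9,11a-octahydrocyclodeca[b]furan-4-yl (2R,3S)-2,3-dimethyloxirane-2-carboxylate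
Product: 27 [(1R,2R,4R,6R,8S,9Z,11R)-4,9-dimethyl-14-methylidene-8-[(2-methylpropanoyl)oxy]-13-oxo-5,12-dioxatricyclo[9.3.0.0(4,6)]tetradec-9-en-2-yl] (2R,3S)-2,3-dimethyloxirane-2-carboxylate (CNP0117882.3)
Conditions: mCPBA, CH2Cl2, −20 → 0 °C
Reagents that add atoms: 3-chloroperoxybenzoic acid, OOC(=O)c1cccc(Cl)c1
Why: Prilezhaev epoxidation; C1=C10 is the only electron-rich olefin (C4=C5 lies between two acyloxy-bearing carbons, C11=C13 is conjugated to the lactone). Stereospecific syn addition to the E olefin gives the trans epoxide, and attack on the outer face of the ring conformer with C14 on the β side should give 1R,10R.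

## Compound list

1 | (S)-(+)-carvone | CC1=CC[C@@H](CC1=O)C(C)=C | starting material
2 | (1S,5S)-2-methyl-5-(prop-1-en-2-yl)cyclohex-2-en-1-ol | CC1=CC[C@@H](C[C@@H]1O)C(C)=C | intermediate
3 | tert-butyldimethyl{[(1S,5S)-2-methyl-5-(prop-1-en-2-yl)cyclohex-2-en-1-yl]oxy}silane | CC1=CC[C@@H](C[C@@H]1O[Si](C)(C)C(C)(C)C)C(C)=C | intermediate
4 | (4S,6S)-4-[(tert-butyldimethylsilyl)oxy]-3-methyl-6-(prop-1-en-2-yl)cyclohex-2-en-1-one | CC1=CC(=O)[C@@H](C[C@@H]1O[Si](C)(C)C(C)(C)C)C(C)=C | intermediate
5 | (4-methoxyphenyl)methanol | COc1ccc(CO)cc1 | starting material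
6 | 1-[(ethenyloxy)methyl]-4-methoxybenzene | C=COCc1ccc(OC)cc1 | intermediate
7 | 1-[(1,2-dibromoethoxy)methyl]-4-methoxybenzene (racemic) | BrCC(Br)OCc1ccc(OC)cc1 | intermediate
8 | 1-{[(Z)-2-bromoethenyl]oxymethyl}-4-methoxybenzene | Br/C=C\OCc1ccc(OC)cc1 | intermediate
9 | (Z)-2-[(4-methoxyphenyl)methoxy]ethenyllithium | [Li]/C=C\OCc1ccc(OC)cc1 | intermediate
10 | dichloro{(Z)-2-[(4-methoxyphenyl)methoxy]ethenyl}cerium | Cl[Ce](Cl)/C=C\OCc1ccc(OC)cc1 | intermediate
11 | (1S,4S,6S)-4-[(tert-butyldimethylsilyl)oxy]-1-{(Z)-2-[(4-methoxyphenyl)methoxy]ethenyl}-3-methyl-6-(prop-1-en-2-yl)cyclohex-2-en-1-ol | CC1=C[C@@](O)(/C=C\OCc2ccc(OC)cc2)[C@@H](C[C@@H]1O[Si](C)(C)C(C)(C)C)C(C)=C | intermediate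
12 | potassium alkoxide of 11 | CC1=C[C@@](O[K])(/C=C\OCc2ccc(OC)cc2)[C@@H](C[C@@H]1O[Si](C)(C)C(C)(C)C)C(C)=C | intermediate
13 | potassium (1Z,3R,5E,8S,9Z)-8-[(tert-butyldimethylsilyl)oxy]-3-[(4-methoxyphenyl)methoxy]-5,9-dimethylcyclodeca-1,5,9-trien-1-olate | [K]O/C1=C\[C@H](OCc2ccc(OC)cc2)C/C(C)=C/C[C@H](O[Si](C)(C)C(C)(C)C)/C(C)=C\1 | intermediate
14 | tert-butyl 2-[(1R,3Z,5S,7E,10R)-5-[(tert-butyldimethylsilyl)oxy]-10-[(4-methoxyphenyl)methoxy]-4,8-dimethyl-2-oxocyclodeca-3,7-dien-1-yl]acetate | O=C1/C=C(/C)[C@@H](O[Si](C)(C)C(C)(C)C)C/C=C(\C)C[C@@H](OCc2ccc(OC)cc2)[C@H]1CC(=O)OC(C)(C)C | intermediate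
15 | tert-butyl 2-[(1R,3Z,5S,7E,10R)-5-[(tert-butyldimethylsilyl)oxy]-10-hydroxy-4,8-dimethyl-2-oxocyclodeca-3,7-dien-1-yl]acetate | O=C1/C=C(/C)[C@@H](O[Si](C)(C)C(C)(C)C)C/C=C(\C)C[C@@H](O)[C@H]1CC(=O)OC(C)(C)C | intermediate
16 | (2E)-2-methylbut-2-en-1-ol | C/C=C(\C)CO | starting material
17 | [(2S,3S)-2,3-dimethyloxiran-2-yl]methanol | OC[C@]1(C)O[C@H]1C | intermediate
18 | (2R,3S)-2,3-dimethyloxirane-2-carbaldehyde | O=C[C@]1(C)O[C@H]1C | intermediate
19 | tert-butyl 2-[(1S,2R,3Z,5S,7E,10R)-5-[(tert-butyldimethylsilyl)oxy]-10-{[(2R,3S)-2,3-dimethyloxirane-2-carbonyl]oxy}-2-hydroxy-4,8-dimethylcyclodeca-3,7-dien-1-yl]acetate | O[C@@H]1/C=C(/C)[C@@H](O[Si](C)(C)C(C)(C)C)C/C=C(\C)C[C@@H](OC(=O)[C@]2(C)O[C@H]2C)[C@H]1CC(=O)OC(C)(C)C | intermediate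
20 | (3aR,4R,6E,9S,10Z,11aR)-9-[(tert-butyldimethylsilyl)oxy]-6,10-dimethyl-2-oxo-2,3,3a,4,5,8,9,11a-octahydrocyclodeca[b]furan-4-yl (2R,3S)-2,3-dimethyloxirane-2-carboxylate | C1C(=O)O[C@@H]2/C=C(/C)[C@@H](O[Si](C)(C)C(C)(C)C)C/C=C(\C)C[C@@H](OC(=O)[C@]3(C)O[C@H]3C)[C@@H]12 | intermediate
21 | lithium enolate of 20 | C1=C(O[Li])O[C@@H]2/C=C(/C)[C@@H](O[Si](C)(C)C(C)(C)C)C/C=C(\C)C[C@@H](OC(=O)[C@]3(C)O[C@H]3C)[C@@H]12 | intermediate
22 | 3-[(dimethylamino)methyl] derivative of 20 (mixture at C11) | CN(C)CC1C(=O)O[C@@H]2/C=C(/C)[C@@H](O[Si](C)(C)C(C)(C)C)C/C=C(\C)C[C@@H](OC(=O)[C@]3(C)O[C@H]3C)[C@@H]12 | intermediate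
23 | trimethylammonium iodide of 22 (mixture at C11) | C[N+](C)(C)CC1C(=O)O[C@@H]2/C=C(/C)[C@@H](O[Si](C)(C)C(C)(C)C)C/C=C(\C)C[C@@H](OC(=O)[C@]3(C)O[C@H]3C)[C@@H]12.[I-] | intermediate
24 | (3aR,4R,6E,9S,10Z,11aR)-9-[(tert-butyldimethylsilyl)oxy]-6,10-dimethyl-3-methylidene-2-oxo-2,3,3a,4,5,8,9,11a-octahydrocyclodeca[b]furan-4-yl (2R,3S)-2,3-dimethyloxirane-2-carboxylate | C=C1C(=O)O[C@@H]2/C=C(/C)[C@@H](O[Si](C)(C)C(C)(C)C)C/C=C(\C)C[C@@H](OC(=O)[C@]3(C)O[C@H]3C)[C@@H]12 | intermediate
25 | (3aR,4R,6E,9S,10Z,11aR)-9-hydroxy-6,10-dimethyl-3-methylidene-2-oxo-2,3,3a,4,5,8,9,11a-octahydrocyclodeca[b]furan-4-yl (2R,3S)-2,3-dimethyloxirane-2-carboxylate | C=C1C(=O)O[C@@H]2/C=C(/C)[C@@H](O)C/C=C(\C)C[C@@H](OC(=O)[C@]3(C)O[C@H]3C)[C@@H]12 | intermediate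
26 | (3aR,4R,6E,9S,10Z,11aR)-6,10-dimethyl-3-methylidene-9-[(2-methylpropanoyl)oxy]-2-oxo-2,3,3a,4,5,8,9,11a-octahydrocyclodeca[b]furan-4-yl (2R,3S)-2,3-dimethyloxirane-2-carboxylate | C=C1C(=O)O[C@@H]2/C=C(/C)[C@@H](OC(=O)C(C)C)C/C=C(\C)C[C@@H](OC(=O)[C@]3(C)O[C@H]3C)[C@@H]12 | intermediate
27 | CNP0117882.3, [(1R,2R,4R,6R,8S,9Z,11R)-4,9-dimethyl-14-methylidene-8-[(2-methylpropanoyl)oxy]-13-oxo-5,12-dioxatricyclo[9.3.0.0(4,6)]tetradec-9-en-2-yl] (2R,3S)-2,3-dimethyloxirane-2-carboxylate | C=C1C(=O)O[C@@H]2/C=C(/C)[C@@H](OC(=O)C(C)C)C[C@H]3O[C@]3(C)C[C@@H](OC(=O)[C@]3(C)O[C@H]3C)[C@@H]12 | target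

## Step count and least certain steps

Total step count: 15. Longest linear sequence: 11 steps (steps 1, 2, 3, 6, 7, 8, 11, 12, 13, 14, 15, from 1 to 27). Steps 4–5 and 9–10 are two-step side branches.

**Step 7 (key step).** Without a crown ether the rearrangement may be slow, and the β-alkoxy enolate may then lose the C8 alkoxide by elimination or be alkylated from the wrong face if the potassium bridge is not kept; a boat-like pathway would in addition erode the transfer of chirality to C8. The fallback separates the two events and sets out from 11. The rearrangement is run with KH and 18-crown-6 in THF at 0 °C and the enolate is protonated at −78 °C to give (2Z,4S,6E,9R)-4-[(tert-butyldimethylsilyl)oxy]-9-[(4-methoxyphenyl)methoxy]-3,7-dimethylcyclodeca-2,6-dien-1-one F1, which has no stereocentre at C7. This ketone is then enolised with LiN(SiMe3)2 at −78 °C, where lithium chelates O6 and the C8 ether, and alkylated with tert-butyl bromoacetate; C7 can also be equilibrated α to the ketone. The fallback comes back to the route at 14.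

**Step 6.** Facial selectivity of the 1,2-addition may be poor, because axial attack on the cyclohexenone competes with the required attack trans to the isopropenyl group.

**Step 11.** The intramolecular hydride transfer may be slow if the ring cannot reach the chair-like samarium chelate, and the acid used for lactonisation may start transannular reactions of the diene. The fallback sets out from 14 and relies on substrate control and a separate esterification.
- Reduction with NaBH4 and CeCl3·7H2O gives tert-butyl 2-[(1S,2R,3Z,5S,7E,10R)-5-[(tert-butyldimethylsilyl)oxy]-2-hydroxy-10-[(4-methoxyphenyl)methoxy]-4,8-dimethylcyclodeca-3,7-dien-1-yl]acetate F2; a C6 epimer, if formed, is separated.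
- Lactonisation with catalytic CSA gives (3aR,4R,6E,9S,10Z,11aR)-9-[(tert-butyldimethylsilyl)oxy]-4-[(4-methoxyphenyl)methoxy]-6,10-dimethyl-3a,4,5,8,9,11a-hexahydrocyclodeca[b]furan-2(3H)-one F3.
- DDQ gives (3aR,4R,6E,9S,10Z,11aR)-9-[(tert-butyldimethylsilyl)oxy]-4-hydroxy-6,10-dimethyl-3a,4,5,8,9,11a-hexahydrocyclodeca[b]furan-2(3H)-one F4.
- F4 is esterified at once, to forestall relactonisation, with (2R,3S)-2,3-dimethyloxirane-2-carboxylic acid F5 (made from 18 with NaClO2) using 2,4,6-trichlorobenzoyl chloride, Et3N and DMAP. The fallback comes back to the route at 20.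

**Step 12.** The free lithium enolate at C11 lies cis to the C8 ester and may attack its carbonyl group (intramolecular C-acylation) before it meets the iminium salt. The fallback sets out from 20 and avoids a free enolate: deprotonation with LiN(i-Pr)2 in the presence of Me3SiCl (in situ quench) gives the trimethylsilyl ketene acetal of 20 F6, which reacts with the iminium salt in a Mannich reaction of the silyl ketene acetal type. The fallback comes back to the route at 22, from which quaternisation and elimination follow as in step 12.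

**Step 15.** The peracid may attack the wrong face of C1=C10 if the ring of 26 prefers a conformer with C14 on the other side, since facial selectivity rests only on the ring conformation. The fallback sets out from 26 and replaces substrate control by reagent control: epoxidation with the fructose-derived chiral ketone of the Shi epoxidation (the enantiomer that matches the required face) and KHSO5 (as the triple salt 2KHSO5·KHSO4·K2SO4) in a buffered two-phase system at 0 °C. It makes no new compound (F0) and comes back to the route at 27.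

## Further compounds

F1 | step 7 | (2Z,4S,6E,9R)-4-[(tert-butyldimethylsilyl)oxy]-9-[(4-methoxyphenyl)methoxy]-3,7-dimethylcyclodeca-2,6-dien-1-one | O=C1/C=C(/C)[C@@H](O[Si](C)(C)C(C)(C)C)C/C=C(\C)C[C@@H](OCc2ccc(OC)cc2)C1
F2 | step 11 | tert-butyl 2-[(1S,2R,3Z,5S,7E,10R)-5-[(tert-butyldimethylsilyl)oxy]-2-hydroxy-10-[(4-methoxyphenyl)methoxy]-4,8-dimethylcyclodeca-3,7-dien-1-yl]acetate | O[C@@H]1/C=C(/C)[C@@H](O[Si](C)(C)C(C)(C)C)C/C=C(\C)C[C@@H](OCc2ccc(OC)cc2)[C@H]1CC(=O)OC(C)(C)C
F3 | step 11 | (3aR,4R,6E,9S,10Z,11aR)-9-[(tert-butyldimethylsilyl)oxy]-4-[(4-methoxyphenyl)methoxy]-6,10-dimethyl-3a,4,5,8,9,11a-hexahydrocyclodeca[b]furan-2(3H)-one | C1C(=O)O[C@@H]2/C=C(/C)[C@@H](O[Si](C)(C)C(C)(C)C)C/C=C(\C)C[C@@H](OCc3ccc(OC)cc3)[C@@H]12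
F4 | step 11 | (3aR,4R,6E,9S,10Z,11aR)-9-[(tert-butyldimethylsilyl)oxy]-4-hydroxy-6,10-dimethyl-3a,4,5,8,9,11a-hexahydrocyclodeca[b]furan-2(3H)-one | C1C(=O)O[C@@H]2/C=C(/C)[C@@H](O[Si](C)(C)C(C)(C)C)C/C=C(\C)C[C@@H](O)[C@@H]12
F5 | step 11 | (2R,3S)-2,3-dimethyloxirane-2-carboxylic acid | OC(=O)[C@]1(C)O[C@H]1C
F6 | step 12 | trimethylsilyl ketene acetal of 20 | C1=C(O[Si](C)(C)C)O[C@@H]2/C=C(/C)[C@@H](O[Si](C)(C)C(C)(C)C)C/C=C(\C)C[C@@H](OC(=O)[C@]3(C)O[C@H]3C)[C@@H]12
F0 | step 15 | none | none
A1 | alternative 1 | methyl (2Z,4R,6E,9S,10Z)-2-(bromomethyl)-9-[(tert-butyldimethylsilyl)oxy]-4-[(4-methoxyphenyl)methoxy]-6,10-dimethyl-12-oxododeca-2,6,10-trienoate | O=C/C=C(/C)[C@@H](O[Si](C)(C)C(C)(C)C)C/C=C(\C)C[C@@H](OCc1ccc(OC)cc1)/C=C(\CBr)C(=O)OC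
A2 | alternative 2 | open-chain triene lactone: (2R,3S)-2,3-dimethyloxirane-2-carboxylate of the 5-ethenyl-4-methylidene-2-oxotetrahydrofuran-3-yl carbinol that carries the E-trisubstituted olefin, the isobutyrate and the isopropenyl terminus | C=C1C(=O)O[C@H](C=C)[C@H]1[C@H](OC(=O)[C@]2(C)O[C@H]2C)C/C(C)=C/C[C@H](OC(=O)C(C)C)C(C)=C
A3 | alternative 3 | (3Z,5S,7E,10R,11E)-5-[(tert-butyldimethylsilyl)oxy]-10-[(4-methoxyphenyl)methoxy]-4,8,12-trimethyl-1-oxacyclotrideca-3,7,11-triene | O1C/C=C(/C)[C@@H](O[Si](C)(C)C(C)(C)C)C/C=C(\C)C[C@@H](OCc2ccc(OC)cc2)/C=C(\C)C1
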